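**Retrosynthetic overview**

1. Target 16 (prostanoid numbering C1–C20 is used throughout) ⇐ cross-metathesis forming C13=C14 between the 4-vinylcyclopentenone acid 13 and (S)-oct-1-en-3-yl acetate 15, which brings C15 and its acetate ready-made.
2. 13 ⇐ tert-butyl ester cleavage and C10=C11 dehydrogenation of the trans-2-alkyl-3-vinylcyclopentanone 9.
3. 9 ⇐ Pd-catalysed decarboxylative ring contraction of the racemic seven-membered β-keto lactone 7 (an oxepane-2,4-dione). The enabling feature: ring atom C7 carries a vinyl group and is bound to the ring oxygen O1 (an allyl ester), while O1–C2(=O)–C3–C4(=O) is a β-keto ester in the same ring. Ionization at C7–O1, bond formation C3→C7 and loss of O1–C2 as CO2 turn ring atoms C3, C4, C5, C6, C7 into C8, C9, C10, C11, C12.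
4. 7 ⇐ acylketene lactonization of hydroxy β-keto ester 5 ⇐ alkylation of 3 with bromide 4 ⇐ Claisen condensation of γ-vinyl-γ-butyrolactone 1 with tert-butyl acetate 2.
5. Ring order: the five-membered lactone of 1 is opened (step 1), the seven-membered lactone is closed (step 3) and then contracted to the only ring of the target (step 4). C12 is set by the catalyst, C8 by equilibration, C15 by the building block.

Key step: step 4

Remark: (3S)-oct-1-en-3-ol (14) is taken as commercially available in enantiopure form.
Remark: the ligand enantiomer in step 4 is a working assignment by analogy with branched attack on the vinyl-substituted π-allyl complex from 2-vinyloxirane; if a model run shows the opposite sense, the (S,S)-ligand is used with no other change.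

**Route**

Step 1
Reactants: 1 (±)-5-ethenyloxolan-2-one (γ-vinyl-γ-butyrolactone); 2 tert-butyl acetate
Product: 3 (±)-tert-butyl 6-hydroxy-3-oxooct-7-enoate (in equilibrium with its five-membered hemiketal)
Conditions: LDA (2.2 equiv), 2 (2.2 equiv), THF, −78 °C; then 1, −78 → −40 °C; AcOH quench
Reagents that add atoms: none
Why: Crossed Claisen condensation of a lactone with the lithium enolate of a tert-butyl ester, in which the β-keto ester enolate that forms protects the ketone from a second addition; no stereocenter is set and the carbinol carbon (future C12) stays racemic by design.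

Step 2
Reactants: 3 (±)-tert-butyl 6-hydroxy-3-oxooct-7-enoate; 4 tert-butyl 7-bromoheptanoate
Product: 5 di-tert-butyl 2-(4-hydroxyhex-5-enoyl)nonanedioate (racemic; both diastereomers)
Conditions: K2CO3 (1.5 equiv), NaI (0.1 equiv), acetone, reflux
Reagents that add atoms: none
Why: Acetoacetic ester C-alkylation with in situ Finkelstein exchange should occur at the doubly activated carbon while carbonate leaves the secondary alcohol alone; the new stereocenter (future C8) needs no control because step 4 erases it.

Step 3
Reactants: 5 di-tert-butyl 2-(4-hydroxyhex-5-enoyl)nonanedioate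
Product: 7 tert-butyl 7-(7-ethenyl-2,4-dioxooxepan-3-yl)heptanoate (racemic; both diastereomers), via acylketene 6 (not isolated)
Conditions: toluene, 110 °C, slow addition to a final 0.005 M, tert-butanol distilled off
Reagents that add atoms: none
Why: Thermal loss of tert-butanol from a β-keto tert-butyl ester gives an acylketene that the C12 hydroxyl should trap intramolecularly (acylketene lactonization, a known way to medium-ring β-keto lactones), with high dilution suppressing dimerization and the simple side-chain tert-butyl ester inert at this temperature.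

Step 4
Reactants: 7 tert-butyl 7-(7-ethenyl-2,4-dioxooxepan-3-yl)heptanoate
Product: 9 tert-butyl 7-[(1R,2R)-2-ethenyl-5-oxocyclopentyl]heptanoate, via ring-contracted β-keto acid 8 (not isolated)
Conditions: Pd2(dba)3·CHCl3 (2.5 mol %), (R,R)-DACH-phenyl Trost ligand (7.5 mol %), degassed 1,4-dioxane, 25 → 60 °C; then DBU (0.2 equiv), 25 °C
Reagents that add atoms: none
Why: Proposed new method: Pd(0) ionizes the allylic C7–O1 bond of the oxepane-2,4-dione to a zwitterionic π-allyl-palladium β-keto carboxylate, whose stabilized α-carbon C3 attacks the internal allyl carbon C7 to give β-keto acid 8, which loses O1–C2 as CO2, so that ring carbons C3–C7 become the cyclopentanone; the closest known reaction types are the Tsuji–Saegusa decarboxylative allylation of allyl β-keto esters and the Pd-catalysed 1,3-O-to-C shift of 5-vinyl-2-alkylidene-tetrahydrofurans to 3-vinylcyclopentanones, here extended to a cyclic allyl β-keto ester and made enantioselective. The one ring is closed by 5-exo attack of C3 on the substituted terminus of the π-allyl unit, which the three-atom tether C4–C5–C6 should make faster than 7-endo attack at the CH2 terminus (that path would give the cycloheptenone, the product of a thermal Carroll rearrangement). C12 is set by the chiral ligand: the monosubstituted allyl unit exchanges faces by η3–η1–η3 isomerization at its unsubstituted terminus and by reversible re-closure of the carboxylate, so both C7 epimers of 7 reach the same pair of diastereomeric complexes and the ligand pocket selects one for outer-sphere attack anti to palladium (a dynamic kinetic asymmetric transformation, as with vinyl epoxides). C8 is erased at the quaternary β-keto acid and its enol and is then set under thermodynamic control by DBU, trans to the vinyl group, which is why all four stereoisomers of 7 should converge on one product. The step needs branched over linear regioselectivity and face exchange faster than C–C bond formation; the ring size of the product and the terminal vinyl group of the substrate are what secure them.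

Step 5
Reactants: 9 tert-butyl 7-[(1R,2R)-2-ethenyl-5-oxocyclopentyl]heptanoate
Product: 12 tert-butyl 7-[(1R,2S)-2-ethenyl-5-oxocyclopent-3-en-1-yl]heptanoate, via kinetic lithium enolate 10 (not isolated), via α-sulfilimine adduct 11 (not isolated)
Conditions: LDA (1.05 equiv), THF, −78 °C; then N-tert-butylbenzenesulfinimidoyl chloride (1.2 equiv), −78 °C
Reagents that add atoms: none
Why: Kinetic deprotonation of the 2,3-disubstituted cyclopentanone should occur at the unsubstituted C10 methylene, and the enolate is S-functionalized and undergoes syn-elimination at −78 °C (Mukaiyama dehydrogenation), placing the double bond at C10=C11 only and leaving C8 and C12 untouched (the descriptor at C12 changes from R to S only through the priority rules).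

Step 6
Reactants: 12 tert-butyl 7-[(1R,2S)-2-ethenyl-5-oxocyclopent-3-en-1-yl]heptanoate
Product: 13 7-[(1R,2S)-2-ethenyl-5-oxocyclopent-3-en-1-yl]heptanoic acid
Conditions: TFA–CH2Cl2 (1:4), 0 °C → 25 °C
Reagents that add atoms: none
Why: Acidolysis of the tert-butyl ester (loss of isobutene) should leave the acid-stable cyclopentenone and the vinyl group intact and avoids any base that could move the doubly allylic C12 hydrogen into conjugation.

Step 7
Reactants: 14 (3S)-oct-1-en-3-ol
Product: 15 (3S)-oct-1-en-3-yl acetate
Conditions: Ac2O (1.5 equiv), pyridine, DMAP (cat.), CH2Cl2, 0 → 25 °C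
Reagents that add atoms: acetic anhydride, CC(=O)OC(C)=O
Why: DMAP-catalysed O-acylation of the secondary allylic alcohol does not touch the stereocenter, which becomes C15 of the target.

Step 8
Reactants: 13 7-[(1R,2S)-2-ethenyl-5-oxocyclopent-3-en-1-yl]heptanoic acid; 15 (3S)-oct-1-en-3-yl acetate
Product: 16 7-[(1R,2S)-2-[(1E,3S)-3-acetoxyoct-1-en-1-yl]-5-oxocyclopent-3-en-1-yl]heptanoic acid (the target)
Conditions: Hoveyda–Grubbs II catalyst (5 mol %), 15 (3 equiv), 1,4-benzoquinone (10 mol %), CH2Cl2, 40 °C
Reagents that add atoms: none
Why: Olefin cross-metathesis between the vinyl group at C12 and the terminal alkene of the allylic acetate (ethene is lost) should form C13=C14 with E geometry under thermodynamic control, while the electron-poor cyclic enone C10=C11 stays out of metathesis, the free acid and the acetate are tolerated, and C15 arrives unchanged with 15.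

**Compound list**

1 | (±)-5-ethenyloxolan-2-one | C=CC1CCC(=O)O1 | starting material
2 | tert-butyl acetate | CC(=O)OC(C)(C)C | starting material
3 | (±)-tert-butyl 6-hydroxy-3-oxooct-7-enoate | C=CC(O)CCC(=O)CC(=O)OC(C)(C)C | intermediate
4 | tert-butyl 7-bromoheptanoate | BrCCCCCCC(=O)OC(C)(C)C | starting material
5 | di-tert-butyl 2-(4-hydroxyhex-5-enoyl)nonanedioate (racemic; both diastereomers) | C=CC(O)CCC(=O)C(CCCCCCC(=O)OC(C)(C)C)C(=O)OC(C)(C)C | intermediate
6 | tert-butyl 12-hydroxy-9-oxo-8-(oxomethylidene)tetradec-13-enoate (acylketene; not isolated) | C=CC(O)CCC(=O)C(=C=O)CCCCCCC(=O)OC(C)(C)C | intermediate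
7 | tert-butyl 7-(7-ethenyl-2,4-dioxooxepan-3-yl)heptanoate (racemic; both diastereomers) | C=CC1CCC(=O)C(CCCCCCC(=O)OC(C)(C)C)C(=O)O1 | intermediate
8 | (5R)-1-(7-tert-butoxy-7-oxoheptyl)-5-ethenyl-2-oxocyclopentane-1-carboxylic acid (both epimers at the quaternary carbon; not isolated) | C=C[C@H]1CCC(=O)C1(CCCCCCC(=O)OC(C)(C)C)C(=O)O | intermediate
9 | tert-butyl 7-[(1R,2R)-2-ethenyl-5-oxocyclopentyl]heptanoate | C=C[C@H]1CCC(=O)[C@@H]1CCCCCCC(=O)OC(C)(C)C | intermediate
10 | kinetic lithium enolate of 9 (C9–C10 enolate; not isolated) | C=C[C@H]1CC=C([O-])[C@@H]1CCCCCCC(=O)OC(C)(C)C.[Li+] | intermediate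
11 | C10 N-tert-butyl-S-phenylsulfilimine adduct of 9 (not isolated) | C=C[C@H]1CC(S(=NC(C)(C)C)c2ccccc2)C(=O)[C@@H]1CCCCCCC(=O)OC(C)(C)C | intermediate
12 | tert-butyl 7-[(1R,2S)-2-ethenyl-5-oxocyclopent-3-en-1-yl]heptanoate | C=C[C@H]1C=CC(=O)[C@@H]1CCCCCCC(=O)OC(C)(C)C | intermediate
13 | 7-[(1R,2S)-2-ethenyl-5-oxocyclopent-3-en-1-yl]heptanoic acid | C=C[C@H]1C=CC(=O)[C@@H]1CCCCCCC(=O)O | intermediate
14 | (3S)-oct-1-en-3-ol | CCCCC[C@@H](C=C)O | starting material
15 | (3S)-oct-1-en-3-yl acetate | CCCCC[C@@H](C=C)OC(C)=O | intermediate
16 | 7-[(1R,2S)-2-[(1E,3S)-3-acetoxyoct-1-en-1-yl]-5-oxocyclopent-3-en-1-yl]heptanoic acid | CCCCC[C@@H](/C=C/[C@H]1C=CC(=O)[C@@H]1CCCCCCC(=O)O)OC(C)=O | target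

**Step count**

Total steps: 8. Longest linear sequence: 7 (steps 1–6 and 8; step 7 prepares the coupling partner).

**Steps most likely to fail**

1. Step 4 (Proposed new method). The C–C bond may form at the CH2 terminus of the π-allyl unit and give the seven-membered carbocycle, or the π-allyl complex may lose a proton to a diene instead of being alkylated. Ring closure may also outrun face exchange, so that facial discrimination by the ligand is poor or of the wrong sense. The fallback uses known chemistry and gives up the ring contraction. It sets out from bromide 4: LiCl-assisted zinc insertion (Zn dust, LiCl, THF, 50 °C) should give tert-butyl 7-(bromozincio)heptanoate F1. Negishi coupling of F1 with commercial 2-iodocyclopent-2-en-1-one (Pd(PPh3)4 cat., THF) should give tert-butyl 7-(5-oxocyclopent-1-en-1-yl)heptanoate F2. Rhodium(I)/(S)-BINAP-catalysed Hayashi–Miyaura 1,4-addition of potassium vinyltrifluoroborate to F2 (ligand enantiomer chosen by analogy with additions to cyclopent-2-en-1-one), followed by DBU equilibration to the trans isomer, should give 9, where the route is rejoined at step 5.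

2. Step 3. The hemiketal tautomer of 5 may dehydrate to the exocyclic enol ether, or the acylketene may be captured intermolecularly (oligomerization) instead of closing the seven-membered ring. The fallback replaces thermal acylketene formation by thiophilic activation at room temperature and sets out from lactone 1. Claisen condensation of 1 with the lithium enolate of S-tert-butyl thioacetate should give S-tert-butyl 6-hydroxy-3-oxooct-7-enethioate F3. Alkylation of F3 with 4 (K2CO3, NaI, acetone) should give tert-butyl 8-[(tert-butylsulfanyl)carbonyl]-12-hydroxy-9-oxotetradec-13-enoate F4. Silver(I) trifluoroacetate-mediated lactonization of F4 (Na2HPO4, THF, 25 °C, high dilution) should give 7, where the route is rejoined at step 4.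

3. Step 8. Productive metathesis between two allylically branched terminal alkenes may be slow, so that homodimerization of 15 and ruthenium hydride-mediated migration of the doubly allylic C12 hydrogen (conjugation of the vinyl group) take over. The fallback moves the coupling ahead of the sensitive dienone stage and sets out from 9 and 14. Silylation of 14 (TBSCl, imidazole) should give tert-butyl(dimethyl){[(3S)-oct-1-en-3-yl]oxy}silane F5. Cross-metathesis of 9 with F5 should give tert-butyl 7-[(1R,2R)-2-[(1E,3S)-3-(tert-butyldimethylsilyloxy)oct-1-en-1-yl]-5-oxocyclopentyl]heptanoate F6. Dehydrogenation as in step 5 should give tert-butyl 7-[(1R,2S)-2-[(1E,3S)-3-(tert-butyldimethylsilyloxy)oct-1-en-1-yl]-5-oxocyclopent-3-en-1-yl]heptanoate F7. HF·pyridine should give tert-butyl 7-[(1R,2S)-2-[(1E,3S)-3-hydroxyoct-1-en-1-yl]-5-oxocyclopent-3-en-1-yl]heptanoate F8. Acetylation (Ac2O, pyridine) should give tert-butyl 7-[(1R,2S)-2-[(1E,3S)-3-acetoxyoct-1-en-1-yl]-5-oxocyclopent-3-en-1-yl]heptanoate F9. Cleavage of the tert-butyl ester with 85 % aqueous H3PO4 in toluene should give the target 16.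

**Further compounds**

F1 | step 4 | tert-butyl 7-(bromozincio)heptanoate | Br[Zn]CCCCCCC(=O)OC(C)(C)C
F2 | step 4 | tert-butyl 7-(5-oxocyclopent-1-en-1-yl)heptanoate | O=C1CCC=C1CCCCCCC(=O)OC(C)(C)C
F3 | step 3 | S-tert-butyl 6-hydroxy-3-oxooct-7-enethioate | C=CC(O)CCC(=O)CC(=O)SC(C)(C)C
F4 | step 3 | tert-butyl 8-[(tert-butylsulfanyl)carbonyl]-12-hydroxy-9-oxotetradec-13-enoate | C=CC(O)CCC(=O)C(CCCCCCC(=O)OC(C)(C)C)C(=O)SC(C)(C)C
F5 | step 8 | tert-butyl(dimethyl){[(3S)-oct-1-en-3-yl]oxy}silane | CCCCC[C@@H](C=C)O[Si](C)(C)C(C)(C)C
F6 | step 8 | tert-butyl 7-[(1R,2R)-2-[(1E,3S)-3-(tert-butyldimethylsilyloxy)oct-1-en-1-yl]-5-oxocyclopentyl]heptanoate | CCCCC[C@@H](/C=C/[C@H]1CCC(=O)[C@@H]1CCCCCCC(=O)OC(C)(C)C)O[Si](C)(C)C(C)(C)C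
F7 | step 8 | tert-butyl 7-[(1R,2S)-2-[(1E,3S)-3-(tert-butyldimethylsilyloxy)oct-1-en-1-yl]-5-oxocyclopent-3-en-1-yl]heptanoate | CCCCC[C@@H](/C=C/[C@H]1C=CC(=O)[C@@H]1CCCCCCC(=O)OC(C)(C)C)O[Si](C)(C)C(C)(C)C
F8 | step 8 | tert-butyl 7-[(1R,2S)-2-[(1E,3S)-3-hydroxyoct-1-en-1-yl]-5-oxocyclopent-3-en-1-yl]heptanoate | CCCCC[C@@H](/C=C/[C@H]1C=CC(=O)[C@@H]1CCCCCCC(=O)OC(C)(C)C)O
F9 | step 8 | tert-butyl 7-[(1R,2S)-2-[(1E,3S)-3-acetoxyoct-1-en-1-yl]-5-oxocyclopent-3-en-1-yl]heptanoate | CCCCC[C@@H](/C=C/[C@H]1C=CC(=O)[C@@H]1CCCCCCC(=O)OC(C)(C)C)OC(C)=O
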